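## Analysis of the target

The target, 2,3,5-tribromo-6-(3,5-dibromo-2-methoxyphenoxy)phenol (13), is a diaryl ether of two benzene rings. It has no stereocentre and is achiral, so only constitution has to be controlled. Ring B is numbered C1 (OH), C2 (bridging O), C3 (Br), C4 (H), C5 (Br), C6 (Br); ring A is C1' (bridging O), C2' (OMe), C3' (Br), C4' (H), C5' (Br), C6' (H). Both rings are catechol-type, and their non-bridging oxygens differ only in that one is methylated and the other free, so the two must be told apart by the way the molecule is assembled. The five aryl C–Br bonds exclude hydrogenolysis, zerovalent palladium and strongly basic organometallics once bromine is present, and the free phenol must not be exposed during diazonium chemistry. The real difficulty is ring B: its bromines do not follow the hydroxyl, since C4 (para to OH) is unsubstituted while C3 and C5 (meta to OH) are brominated. The strategy rests on the fact that C3 and C5 are para and ortho to C6. A nitrogen donor placed at C6 therefore directs bromine to exactly those two carbons and can afterwards be exchanged for the C6 bromine. On ring A, C3' and C5' are ortho and para to the C2' oxygen, the natural sites of a free phenol.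

## Retrosynthetic reasoning

13 to 12: the O–CH2Ph bond at C1 is cut last. Keeping the ring B oxygen as a benzyl ether until the end prevents it from acting as a free phenol director toward C4, from being methylated, and from interfering with the diazonium step. A benzyl ether is chosen because a boron Lewis acid removes it at low temperature without reducing C–Br bonds or cleaving the methyl ether.

12 to 10 through 11: the C6–Br bond is traced back to a C6–N bond. Ipso replacement through diazonium salt 11 puts the bromine where the nitrogen was, so this bromine needs no regiocontrol. The forward reaction only requires that no free phenol be present, which is why methylation comes first.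

10 to 9: the O–CH3 bond on ring A is cut. In 9 the C2' hydroxyl is the only free phenol, so methylation settles which oxygen carries the methyl group. The only selectivity needed is O over N, and the amine in 9 is hindered and electron-poor.

9 to 8: the four C–Br bonds at C3, C5, C3' and C5' are cut together. In 8 the strongest donor of each ring (NH2 at C6, OH at C2') points at precisely these four carbons and the bridging oxygen reinforces the choice on ring B. One electrophilic bromination should therefore install all four halogens.

8 to 7: the amine is traced to a nitro group. The nitro group is kept through the earlier steps because it acidifies the neighbouring hydroxyl for selective benzylation and is inert to peracid. It is reduced only immediately before bromination because the aminophenol ether 8 is oxidation-prone.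

7 to 5 through 6: the C2' hydroxyl is traced to a formyl group. The aldehyde in 5 is what makes ring A electrophilic for ether formation. Oxidative aryl migration then converts it into the oxygen via formate 6.

5 to 3 and 4: the O–C1' bond of the diaryl ether is cut. This side is chosen because ring A can carry an ortho-formyl-activated fluorine (4). The alternative cut at O–C2 would need substitution at a position of ring B that is meta to nitro and not activated. The phenol 3 serves as the nucleophile.

3 to 1 and 2: the O–benzyl bond is cut. In 1 the hydroxyl flanked by the nitro group is much the more acidic, so alkylation of the monoanion with 2 should mark that oxygen and leave the other free for the ether formation.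

## Alternatives that were turned down

Alternative 1: Ring B is cut at C2–C3 and C5–C6 into the aryloxyacetone A2 (made from the ring A phenol A4) and sodium nitromalonaldehyde A3. In the forward direction, aqueous alkali would condense both alpha carbons of A2 with the two formyl groups of A3 and aromatise to the nitrophenol A1. After reduction of the nitro group of A1, the C4 nitrogen would direct bromine to C3 and C5 and the hydroxyl would direct to C6; the nitrogen would then be removed reductively.
- For: ring A arrives with its bromines and methyl ether in place, so the OMe/OH question and the ring A regiochemistry need no selectivity at all. On this point it is stronger than the chosen route.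
- Against: A3 is a shock-sensitive salt. A2 can self-condense under the same basic conditions and carries a hindered, doubly ortho-substituted aryloxy group on the reacting methylene. The intermediate after reduction is a para-aminophenol, a substitution pattern that electrophilic bromine tends to oxidise to a quinone imine rather than substitute. The nitrogen is finally discarded and not used. A4 has its bromines meta to the hydroxyl and needs its own multistep preparation.
- Comparison: the step count is no shorter. The chosen route offers a director that ends up as one of the target's bromines and never places a free hydroxyl and an amine para to each other on one ring.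

Alternative 2: Ring B is cut at C2–C3 and C1–C6 into 3,5-dibromo-2-pyrone A6 and the aryloxyethynyl boronate A7. In the forward direction a [4+2] cycloaddition followed by decarboxylative aromatisation would give the aryl boronate A5. Oxidation of the C–B bond would then give the C1 hydroxyl, and a final bromination would have to go to C6.
- For: the C3 and C5 bromines come with the pyrone without any regiochemical question, boron sits where oxygen is needed, and the route is convergent. On ring B bromine placement it is more direct than the chosen route.
- Against: A7 is a fragile ynol-ether boronate that must be made from A4 in several steps. Pyrone–alkyne cycloadditions need forcing temperatures. The required orientation joins the oxygen-bearing alkyne carbon to the bromine-bearing pyrone carbon, the most congested union. After oxidation the last bromine must go ortho to the hydroxyl (C6) while the para position C4 is also free, so only steric shielding by the flanking bromines would stand against the wrong isomer.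
- Comparison: the chosen route places the C6 bromine by ipso substitution of nitrogen, which has no positional ambiguity, and uses only robust intermediates.

Alternative 3: The O–C2 and C3–Br bonds are cut together. Halogen–magnesium exchange on the iodo triflate A9 would generate the C2–C3 aryne. The magnesium aryloxide of A4 would add at C2 under the influence of the boryl group at C1, and the C3 arylmagnesium would be quenched with an electrophilic bromine donor to give A8. Oxidation of the C–B bond would then finish the synthesis.
- For: this has the shortest endgame of all the options and forms the hindered diaryl ether without activating groups. In convergence it is clearly stronger than the chosen route.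
- Against: A9 is a pentasubstituted benzene whose preparation carries all the regiochemical problems of ring B with it. The exchange reagent must discriminate iodine from four aryl bromides and must not add to the boronate. A hindered, electron-poor aryloxide is a weak aryne trap, so addition of the alkyl group of the exchange reagent is a likely competitor.
- Comparison: the chosen route never generates an organometallic in the presence of C–Br bonds and relies on donor-controlled substitution, at the price of a longer linear sequence.

Key step: step 5

Remark: the ring numbering of the analysis is used throughout; the target has no stereocentre, so no configuration has to be set.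

## Route

Step 1
Reactants: 1 3-nitrocatechol; 2 benzyl bromide
Product: 3 2-(benzyloxy)-3-nitrophenol
Conditions: Li2CO3 (1.1 equiv), BnBr (1.05 equiv), DMF, 50 °C
Reagents that add atoms: none
Why: Williamson O-alkylation of the monoanion; the hydroxyl next to the nitro group is by far the more acidic, so one equivalent of the weak base Li2CO3 should ionise only that oxygen, and because 3 is a weaker acid than 1 a second benzylation is disfavoured.

Step 2
Reactants: 3 2-(benzyloxy)-3-nitrophenol; 4 2-fluorobenzaldehyde
Product: 5 2-[2-(benzyloxy)-3-nitrophenoxy]benzaldehyde
Conditions: K2CO3, DMF, 110 °C
Reagents that add atoms: none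
Why: Nucleophilic aromatic substitution (SNAr); the ortho formyl group stabilises the Meisenheimer adduct and fluoride is the best leaving group for addition–elimination, while the phenoxide of 3 is not conjugated with the nitro group and stays nucleophilic.

Step 3
Reactants: 5 2-[2-(benzyloxy)-3-nitrophenoxy]benzaldehyde
Product: 7 2-[2-(benzyloxy)-3-nitrophenoxy]phenol, via aryl formate 6 (not isolated)
Conditions: mCPBA, CH2Cl2, rt to 40 °C; aq NaHCO3/Na2S2O3 wash; then K2CO3 (cat.), MeOH, rt
Reagents that add atoms: meta-chloroperoxybenzoic acid (mCPBA), O=C(OO)c1cccc(Cl)c1
Why: Baeyer–Villiger (Dakin-type) oxidation; in the Criegee intermediate the aryl group, made electron-rich by its ortho aryloxy oxygen, should migrate in preference to hydride to give formate 6, which base-catalysed methanolysis cleaves to the phenol; the nitro group and benzyl ether are inert to the peracid.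

Step 4
Reactants: 7 2-[2-(benzyloxy)-3-nitrophenoxy]phenol
Product: 8 2-[3-amino-2-(benzyloxy)phenoxy]phenol
Conditions: Fe powder, AcOH, EtOH/H2O, 70 °C
Reagents that add atoms: none
Why: Béchamp-type dissolving-metal reduction of the nitro group; iron in weak acid leaves the benzyl ether (which hydrogenation could cleave) and the diaryl ether untouched, and the air-sensitive amine would be used directly in the next step.

Step 5
Reactants: 8 2-[3-amino-2-(benzyloxy)phenoxy]phenol
Product: 9 2-[3-amino-2-(benzyloxy)-4,6-dibromophenoxy]-4,6-dibromophenol
Conditions: NBS (4.05 equiv, portionwise), MeCN, −10 °C to rt, dark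
Reagents that add atoms: N-bromosuccinimide, O=C1CCC(=O)N1Br
Why: Fourfold electrophilic aromatic bromination through arenium ions, the reaction type long used for ortho/para halogenation of anilines and phenols with N-bromosuccinimide; no ring closes and no stereocentre forms. On ring B the amine at C6 is the dominant donor and sends bromine to C3 (para) and C5 (ortho); the bridging oxygen at C2 activates the same two carbons, and the other position ortho to nitrogen, C1, is blocked by the benzyloxy group. C4 is meta to nitrogen, is activated only by the benzylated oxygen, and after the first two substitutions lies between two bromines, so it should remain C–H. On ring A the free hydroxyl at C2' outranks the aryloxy oxygen and directs to C5' (para) and then C3' (ortho), the pattern shown by guaiacol-type phenols. Each ring is strongly deactivated once it carries two bromines, which should stop the reaction at four substitutions when four equivalents are used. The required site selectivity on both rings is thus secured by the substrate itself: NH2 at C6 and OH at C2' as the strongest donors, with the ring B oxygen muted as its benzyl ether. Low temperature, portionwise addition and exclusion of light are meant to suppress oxidation of the amine and radical benzylic bromination.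

Step 6
Reactants: 9 2-[3-amino-2-(benzyloxy)-4,6-dibromophenoxy]-4,6-dibromophenol
Product: 10 2-(benzyloxy)-4,6-dibromo-3-(3,5-dibromo-2-methoxyphenoxy)aniline
Conditions: MeI (1.1 equiv), K2CO3, acetone, rt
Reagents that add atoms: iodomethane, CI
Why: Williamson methylation; the dibromophenol of ring A is acidic enough for K2CO3 and its phenoxide is the only strong nucleophile, whereas the amine is flanked by bromine and benzyloxy and deactivated by two bromines, so O-methylation should prevail over N-methylation.

Step 7
Reactants: 10 2-(benzyloxy)-4,6-dibromo-3-(3,5-dibromo-2-methoxyphenoxy)aniline
Product: 12 3-(benzyloxy)-1,2,5-tribromo-4-(3,5-dibromo-2-methoxyphenoxy)benzene, via arenediazonium bromide 11 (not isolated)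
Conditions: t-BuONO (1.5 equiv), CuBr2 (1.5 equiv), MeCN, 0 to 60 °C
Reagents that add atoms: CuBr2 (copper dibromide), Br[Cu]Br; tert-butyl nitrite, CC(C)(C)ON=O (its nitrogen is carried only in 11 and leaves as N2)
Why: Sandmeyer bromodediazoniation under non-aqueous alkyl nitrite conditions; tert-butyl nitrite converts the weakly basic amine into diazonium salt 11, copper-mediated electron transfer releases N2, and the aryl radical takes bromine from CuBr2 at the carbon that carried nitrogen, so the C6 bromine needs no regiocontrol; with the phenol methylated no diazo-oxide can form.

Step 8
Reactants: 12 3-(benzyloxy)-1,2,5-tribromo-4-(3,5-dibromo-2-methoxyphenoxy)benzene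
Product: 13 2,3,5-tribromo-6-(3,5-dibromo-2-methoxyphenoxy)phenol
Conditions: BCl3 (2 equiv), C6HMe5 (3 equiv), CH2Cl2, −78 °C; then H2O
Reagents that add atoms: none
Why: Lewis-acid debenzylation; BCl3 activates the benzylic ether oxygen and the benzyl cation is trapped by pentamethylbenzene in a Friedel–Crafts reaction, which prevents C-benzylation of the product; at −78 °C the aryl methyl ether, the diaryl ether and the C–Br bonds should be untouched, and aqueous quench frees the phenol.

## Compound list

1 | 3-nitrocatechol (3-nitrobenzene-1,2-diol) | Oc1cccc([N+](=O)[O-])c1O | starting material
2 | benzyl bromide | BrCc1ccccc1 | starting material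
3 | 2-(benzyloxy)-3-nitrophenol | Oc1cccc([N+](=O)[O-])c1OCc1ccccc1 | intermediate
4 | 2-fluorobenzaldehyde | O=Cc1ccccc1F | starting material
5 | 2-[2-(benzyloxy)-3-nitrophenoxy]benzaldehyde | O=Cc1ccccc1Oc1cccc([N+](=O)[O-])c1OCc1ccccc1 | intermediate
6 | 2-[2-(benzyloxy)-3-nitrophenoxy]phenyl formate | O=COc1ccccc1Oc1cccc([N+](=O)[O-])c1OCc1ccccc1 | intermediate
7 | 2-[2-(benzyloxy)-3-nitrophenoxy]phenol | Oc1ccccc1Oc1cccc([N+](=O)[O-])c1OCc1ccccc1 | intermediate
8 | 2-[3-amino-2-(benzyloxy)phenoxy]phenol | Oc1ccccc1Oc1cccc(N)c1OCc1ccccc1 | intermediate
9 | 2-[3-amino-2-(benzyloxy)-4,6-dibromophenoxy]-4,6-dibromophenol | Oc1c(Br)cc(Br)cc1Oc1c(Br)cc(Br)c(N)c1OCc1ccccc1 | intermediate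
10 | 2-(benzyloxy)-4,6-dibromo-3-(3,5-dibromo-2-methoxyphenoxy)aniline | COc1c(Br)cc(Br)cc1Oc1c(Br)cc(Br)c(N)c1OCc1ccccc1 | intermediate
11 | 2-(benzyloxy)-4,6-dibromo-3-(3,5-dibromo-2-methoxyphenoxy)benzenediazonium bromide | COc1c(Br)cc(Br)cc1Oc1c(Br)cc(Br)c([N+]#N)c1OCc1ccccc1.[Br-] | intermediate
12 | 3-(benzyloxy)-1,2,5-tribromo-4-(3,5-dibromo-2-methoxyphenoxy)benzene (benzyl ether of the target) | COc1c(Br)cc(Br)cc1Oc1c(Br)cc(Br)c(Br)c1OCc1ccccc1 | intermediate
13 | 2,3,5-tribromo-6-(3,5-dibromo-2-methoxyphenoxy)phenol | COc1c(Br)cc(Br)cc1Oc1c(Br)cc(Br)c(Br)c1O | target

## Step count and least certain steps

Total step count: 8. Longest linear sequence: 8 steps (1 to 13).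

Step 5 (key step). The electron-rich amine may be oxidised (N-bromination followed by oxidative oligomerisation) in competition with ring substitution. Stoichiometric control may also be imperfect, leaving the slower ring A under-brominated or forcing a fifth substitution at C4 or C4'. Fallback, setting out from 7 and returning at 9: NBS (2 equiv) would brominate only ring A of 7, since the nitro group shuts ring B down, giving 2-[2-(benzyloxy)-3-nitrophenoxy]-4,6-dibromophenol F1. Fe/AcOH reduction, which tolerates aryl bromides, would give 2-[3-amino-2-(benzyloxy)phenoxy]-4,6-dibromophenol F2. A second bromination with two equivalents of NBS would then only have to serve the aniline ring and would give 9. This gives up the single operation but keeps the directing logic and halves the oxidant load on the free amine.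

Step 7. After loss of N2, the C6 aryl radical may attack the phenyl ring of the neighbouring benzyloxy group (a Pschorr-type ring closure) or abstract hydrogen from the solvent, both in competition with bromine transfer from CuBr2. Diazotisation of the hindered, weakly basic amine may also be slow. Fallback, setting out from 10 and returning at 13: BCl3/pentamethylbenzene debenzylation would be carried out first to give 2-amino-3,5-dibromo-6-(3,5-dibromo-2-methoxyphenoxy)phenol F3. Classical aqueous diazotisation (NaNO2, 48% HBr, 0 °C) would keep the phenol protonated and give 4,6-dibromo-3-(3,5-dibromo-2-methoxyphenoxy)-2-hydroxybenzenediazonium bromide F4, which CuBr in HBr at 60 °C would convert into 13 directly. With no benzyl group present the intramolecular arylation is impossible, and 12 is bypassed.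

Step 1. Regioselectivity may erode through proton transfer between the two oxygens, and some dibenzylation may occur. Fallback, setting out from 1 and returning at 5: the order of the two O-functionalisations would be inverted. With excess K2CO3 in DMF at 100 °C the dianion of 1 should react with 4 through its more nucleophilic oxygen remote from the nitro group, giving 2-(2-hydroxy-3-nitrophenoxy)benzaldehyde F5. The one remaining hydroxyl of F5 would then be benzylated with 2 (K2CO3, DMF) to give 5, with no choice of site left.

Step 6. N-methylation of the amine may compete with O-methylation if the phenoxide reacts slowly. Fallback, setting out from 9 and returning at 10: Mitsunobu methylation (MeOH, PPh3, diisopropyl azodicarboxylate, THF) engages only pronucleophiles as acidic as the phenol and cannot alkylate the amine. No new intermediate arises.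

Step 3. Hydride migration may compete with aryl migration in the Criegee intermediate and give the benzoic acid instead of the formate. Fallback, setting out from 3 and returning at 7: SNAr of 3 with 2'-fluoroacetophenone (CC(=O)c1ccccc1F; K2CO3, DMF, 130 °C) would give 1-{2-[2-(benzyloxy)-3-nitrophenoxy]phenyl}ethan-1-one F6. Its Baeyer–Villiger oxidation (mCPBA, CF3CO2H cat., CH2Cl2) can only choose between aryl and methyl migration and should give 2-[2-(benzyloxy)-3-nitrophenoxy]phenyl acetate F7, which K2CO3/MeOH would cleave to 7.

## Further compounds

F1 | step 5 | 2-[2-(benzyloxy)-3-nitrophenoxy]-4,6-dibromophenol | Oc1c(Br)cc(Br)cc1Oc1cccc([N+](=O)[O-])c1OCc1ccccc1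
F2 | step 5 | 2-[3-amino-2-(benzyloxy)phenoxy]-4,6-dibromophenol | Oc1c(Br)cc(Br)cc1Oc1cccc(N)c1OCc1ccccc1
F3 | step 7 | 2-amino-3,5-dibromo-6-(3,5-dibromo-2-methoxyphenoxy)phenol | COc1c(Br)cc(Br)cc1Oc1c(Br)cc(Br)c(N)c1O
F4 | step 7 | 4,6-dibromo-3-(3,5-dibromo-2-methoxyphenoxy)-2-hydroxybenzenediazonium bromide | COc1c(Br)cc(Br)cc1Oc1c(Br)cc(Br)c([N+]#N)c1O.[Br-]
F5 | step 1 | 2-(2-hydroxy-3-nitrophenoxy)benzaldehyde | O=Cc1ccccc1Oc1cccc([N+](=O)[O-])c1O
F0 | step 6 | none | none
F6 | step 3 | 1-{2-[2-(benzyloxy)-3-nitrophenoxy]phenyl}ethan-1-one | CC(=O)c1ccccc1Oc1cccc([N+](=O)[O-])c1OCc1ccccc1
F7 | step 3 | 2-[2-(benzyloxy)-3-nitrophenoxy]phenyl acetate | CC(=O)Oc1ccccc1Oc1cccc([N+](=O)[O-])c1OCc1ccccc1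
A1 | alternative 1 | 2-(3,5-dibromo-2-methoxyphenoxy)-4-nitrophenol | COc1c(Br)cc(Br)cc1Oc1cc([N+](=O)[O-])ccc1O
A2 | alternative 1 | 1-(3,5-dibromo-2-methoxyphenoxy)propan-2-one | COc1c(Br)cc(Br)cc1OCC(C)=O
A3 | alternative 1 | sodium nitromalonaldehyde | [Na+].[O-]C=C(C=O)[N+](=O)[O-]
A4 | alternative 1 | 3,5-dibromo-2-methoxyphenol | COc1c(Br)cc(Br)cc1O
A5 | alternative 2 | 2-[3,5-dibromo-2-(3,5-dibromo-2-methoxyphenoxy)phenyl]-4,4,5,5-tetramethyl-1,3,2-dioxaborolane | COc1c(Br)cc(Br)cc1Oc1c(Br)cc(Br)cc1B1OC(C)(C)C(C)(C)O1
A6 | alternative 2 | 3,5-dibromo-2H-pyran-2-one | O=c1occ(Br)cc1Br
A7 | alternative 2 | 2-[(3,5-dibromo-2-methoxyphenoxy)ethynyl]-4,4,5,5-tetramethyl-1,3,2-dioxaborolane | COc1c(Br)cc(Br)cc1OC#CB1OC(C)(C)C(C)(C)O1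
A8 | alternative 3 | 2-[2,3,5-tribromo-6-(3,5-dibromo-2-methoxyphenoxy)phenyl]-4,4,5,5-tetramethyl-1,3,2-dioxaborolane | COc1c(Br)cc(Br)cc1Oc1c(Br)cc(Br)c(Br)c1B1OC(C)(C)C(C)(C)O1
A9 | alternative 3 | 3,4-dibromo-6-iodo-2-(4,4,5,5-tetramethyl-1,3,2-dioxaborolan-2-yl)phenyl trifluoromethanesulfonate | O=S(=O)(Oc1c(I)cc(Br)c(Br)c1B1OC(C)(C)C(C)(C)O1)C(F)(F)F
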